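## Retrosynthetic overview

- Positions use cembrane numbering: C1 bears the isopropyl group, C18 is the 4‑methyl, C19 the CH2OH on C8, C20 the 12‑methyl. The target is (1E,3S,4R,7Z,12R,13S)-3,4-epoxy-13,19-dihydroxycembra-1,7-diene-9,14-dione.
- The 14‑membered ring is closed last, at C1–C2. This is the bond the cembrene cyclase makes, with the same polarity: C1 of the terminal isoprene unit is the nucleophile, C2 of a (Z)-neryl-type end is the electrophile. It is done on the fully oxidised chain by an intramolecular Horner–Wadsworth–Emmons reaction, which gives the 1E‑enone directly.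
- The oxirane is the first ring formed: tartrate‑controlled oxygen transfer to the Δ3(Z) alkene of nerol (C2–C7, C18), so the catalyst sets C3/C4.
- The open chain comes from a three‑component carbonylative B‑alkyl Suzuki coupling: a (Z)-vinyl iodide (C2–C8, C19), CO (C9) and the alkylborane of a ketophosphonate (C10–C14, C1, iPr). The 7Z geometry comes from a (Z)-selective iodo‑Wittig reaction.
- C12/C13 come from a Brown (Z)-crotylboration of ethyl glyoxylate; the phosphonate is added by ester acylation.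

Assumption: diethyl (2‑methylpropyl)phosphonate is taken as a catalogue reagent (otherwise one Arbuzov step from isobutyl bromide and triethyl phosphite).

## Route

Step 1
Reactants: 1 nerol
Product: 2 (2S,3R)-2,3-epoxynerol
Conditions: Ti(OiPr)4 (5 mol %), L-(+)-DET (7.5 mol %), TBHP (decane), 4 Å MS, CH2Cl2, −20 °C
Reagents that add atoms: tert-butyl hydroperoxide CC(C)(C)OO
Why: Sharpless asymmetric epoxidation, in which the Ti–tartrate catalyst epoxidises only the allylic (Z)-alkene and L-(+)-DET delivers oxygen to the face that gives the (2S,3R) cis-epoxide, which is C3(S)/C4(R) of the target with C2 and C5 cis.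

Step 2
Reactants: 2 (2S,3R)-2,3-epoxynerol
Product: 3 (2S,3R)-2,3-epoxyneryl triethylsilyl ether
Conditions: TESCl, imidazole, CH2Cl2, 0 °C
Reagents that add atoms: chlorotriethylsilane CC[Si](Cl)(CC)CC
Why: Silyl ether formation masks the C2 hydroxyl with a group that survives ozonolysis, DIBAL-H and palladium chemistry and can later be oxidised off directly, with no stereocentre touched.

Step 3
Reactants: 3 (2S,3R)-2,3-epoxyneryl triethylsilyl ether
Product: 5 3-[(2R,3S)-2-methyl-3-(triethylsilyloxymethyl)oxiran-2-yl]propanal, via ozonide 4 (not isolated)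
Conditions: O3, CH2Cl2, −78 °C; Me2S, −78 °C → rt
Reagents that add atoms: ozone [O-][O+]=O
Why: Ozonolysis with reductive work-up cleaves the only C=C bond to the C7 aldehyde and acetone, while the epoxide and silyl ether are inert to ozone at −78 °C.

Step 4
Reactants: 5 3-[(2R,3S)-2-methyl-3-(triethylsilyloxymethyl)oxiran-2-yl]propanal; 6 ethyl (triphenylphosphoranylidene)acetate
Product: 8 ethyl (2Z)-2-iodo-5-[(2R,3S)-2-methyl-3-(triethylsilyloxymethyl)oxiran-2-yl]pent-2-enoate, via iodo ylide 7 (not isolated)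
Conditions: 6, NIS, CH2Cl2, −20 °C; then K2CO3, 5, −20 °C → rt
Reagents that add atoms: N-iodosuccinimide O=C1CCC(=O)N1I
Why: Wittig olefination with the iodo ylide made in situ, in which the ester ends up trans to the chain as usual for stabilised ylides, so iodine is cis to C6 (2Z, minor E isomer removed by chromatography) and this fixes the later C6/C9 cis (7Z) geometry.

Step 5
Reactants: 8 ethyl (2Z)-2-iodo-5-[(2R,3S)-2-methyl-3-(triethylsilyloxymethyl)oxiran-2-yl]pent-2-enoate
Product: 9 (2Z)-2-iodo-5-[(2R,3S)-2-methyl-3-(triethylsilyloxymethyl)oxiran-2-yl]pent-2-en-1-ol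
Conditions: DIBAL-H (2.5 equiv), CH2Cl2, −78 °C; Rochelle salt
Reagents that add atoms: none
Why: DIBAL-H 1,2-reduction of the α-iodo enoate gives the allylic alcohol (C19) at −78 °C without touching the vinyl iodide geometry, the epoxide or the TES ether.

Step 6
Reactants: 9 (2Z)-2-iodo-5-[(2R,3S)-2-methyl-3-(triethylsilyloxymethyl)oxiran-2-yl]pent-2-en-1-ol
Product: 10 tert-butyldimethylsilyl ether of 9
Conditions: TBSCl, imidazole, CH2Cl2, 0 °C → rt
Reagents that add atoms: tert-butyldimethylsilyl chloride CC(C)(C)[Si](C)(C)Cl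
Why: Silylation protects the C19 hydroxyl so that the acyl-palladium intermediate of step 10 cannot lactonise and C19 is not oxidised in step 11.

Step 7
Reactants: 11 ethyl glyoxylate; 12 cis-2-butene
Product: 16 ethyl (2S,3R)-2-hydroxy-3-methylpent-4-enoate, via crotylpotassium 13 (not isolated), via crotylborane 14 (not isolated), via borinate 15 (not isolated)
Conditions: 12, KOt-Bu, n-BuLi, THF, −78 → −45 °C; (−)-Ipc2BOMe, −78 °C; BF3·OEt2; 11 (freshly distilled), −78 °C; NaBO3·4H2O, H2O, rt
Reagents that add atoms: none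
Why: Brown asymmetric crotylboration through a closed chair transition state, in which the (Z)-crotyl unit gives the syn Me/OH relationship and the (+)-α-pinene-derived Ipc groups select the aldehyde face that leads to (2S,3R), which is C13(S)/C12(R) of the target.

Step 8
Reactants: 16 ethyl (2S,3R)-2-hydroxy-3-methylpent-4-enoate
Product: 17 ethyl (2S,3R)-2-(tert-butyldimethylsilyloxy)-3-methylpent-4-enoate
Conditions: TBSCl, imidazole, DMF, rt
Reagents that add atoms: tert-butyldimethylsilyl chloride CC(C)(C)[Si](C)(C)Cl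
Why: Silylation protects the C13 hydroxyl before the strongly basic phosphonate acylation and leaves both stereocentres untouched.

Step 9
Reactants: 17 ethyl (2S,3R)-2-(tert-butyldimethylsilyloxy)-3-methylpent-4-enoate; 18 diethyl (2-methylpropyl)phosphonate
Product: 20 diethyl [(5S,6R)-5-(tert-butyldimethylsilyloxy)-2,6-dimethyl-4-oxooct-7-en-3-yl]phosphonate, via lithiated phosphonate 19 (not isolated)
Conditions: 18 (2.2 equiv), n-BuLi (2.1 equiv), THF, −78 °C; then 17, −78 → −20 °C; aq NH4Cl
Reagents that add atoms: none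
Why: Claisen-type acylation of the α-lithio phosphonate by the ester gives the β-ketophosphonate, which is deprotonated by the second equivalent and so protected from over-addition, while C13 is not epimerised at low temperature and the new C1 centre (epimer mixture) later becomes sp2.

Step 10
Reactants: 20 diethyl [(5S,6R)-5-(tert-butyldimethylsilyloxy)-2,6-dimethyl-4-oxooct-7-en-3-yl]phosphonate; 10 tert-butyldimethylsilyl ether of 9; 21 carbon monoxide
Product: 23 open-chain C1–C14 ketophosphonate with C2-OTES and (3S,4R)-epoxide and (7Z)-8-(TBSOCH2)-9-oxo and (12R,13S)-13-OTBS, via alkylborane 22 (not isolated)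
Conditions: 20, 9-BBN (1.2 equiv), THF, 0 °C → rt; then 10, Pd(PPh3)4 (5 mol %), K3PO4, CO (1 atm), THF/toluene, rt
Reagents that add atoms: none
Why: Anti-Markovnikov hydroboration of the only alkene (the ketone flanked by two branched carbons is inert to 9-BBN) followed by carbonylative B-alkyl Suzuki–Miyaura coupling, in which oxidative addition retains the alkene geometry, CO inserts and the alkyl group transfers from boron, makes the C8–C9 and C9–C10 bonds and the 7Z enone in one operation.

Step 11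
Reactants: 23 open-chain C1–C14 ketophosphonate with C2-OTES
Product: 24 open-chain C1–C14 ketophosphonate with C2 aldehyde
Conditions: (COCl)2 (4 equiv), DMSO (8 equiv), CH2Cl2, −78 → −30 °C; Et3N, −78 → 0 °C
Reagents that add atoms: none
Why: Swern oxidation applied directly to the primary TES ether, in which chloride-assisted desilylation by the chlorosulfonium salt and ylide fragmentation give the epoxy aldehyde while the primary allylic and secondary TBS ethers stay on and the oxirane C3–H is not epimerised.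

Step 12
Reactants: 24 open-chain C1–C14 ketophosphonate with C2 aldehyde
Product: 25 13,19-bis-O-TBS ether of the target
Conditions: K2CO3, 18-crown-6, toluene, syringe-pump addition to 2 mM, rt → 50 °C
Reagents that add atoms: none
Why: Intramolecular Horner–Wadsworth–Emmons olefination at high dilution closes the 14-membered ring at C1–C2, the bond and polarity of the cembrene-cyclase closure, because the weak base deprotonates only the phosphonate and elimination through the less hindered oxaphosphetane gives the 1E trisubstituted enone (C3 trans to C14=O) with the oxirane and C12/C13 untouched.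

Step 13
Reactants: 25 13,19-bis-O-TBS ether of the target
Product: 26 (1E,3S,4R,7Z,12R,13S)-3,4-epoxy-13,19-dihydroxycembra-1,7-diene-9,14-dione (target)
Conditions: HF·pyridine, pyridine, THF, 0 °C → rt
Reagents that add atoms: none
Why: Fluoride-mediated desilylation under pyridine-buffered conditions removes both TBS ethers without base (no α-ketol shift or C13 epimerisation) and with too little acidity to open the trisubstituted vinyl epoxide.

## Compound list

1 | nerol, (2Z)-3,7-dimethylocta-2,6-dien-1-ol | CC(C)=CCC/C(C)=C\CO | starting material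
2 | [(2S,3R)-3-methyl-3-(4-methylpent-3-en-1-yl)oxiran-2-yl]methanol | OC[C@@H]1O[C@]1(C)CCC=C(C)C | intermediate
3 | triethyl{[(2S,3R)-3-methyl-3-(4-methylpent-3-en-1-yl)oxiran-2-yl]methoxy}silane | CC[Si](CC)(CC)OC[C@@H]1O[C@]1(C)CCC=C(C)C | intermediate
4 | secondary ozonide of 3 (5,5-dimethyl-1,2,4-trioxolan-3-yl in place of the alkene) | CC[Si](CC)(CC)OC[C@@H]1O[C@]1(C)CCC2OOC(C)(C)O2 | intermediate (not isolated)
5 | 3-[(2R,3S)-2-methyl-3-{[(triethylsilyl)oxy]methyl}oxiran-2-yl]propanal | CC[Si](CC)(CC)OC[C@@H]1O[C@]1(C)CCC=O | intermediate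
6 | ethyl (triphenylphosphoranylidene)acetate | CCOC(=O)C=P(c1ccccc1)(c1ccccc1)c1ccccc1 | starting material
7 | ethyl iodo(triphenylphosphoranylidene)acetate | CCOC(=O)C(I)=P(c1ccccc1)(c1ccccc1)c1ccccc1 | intermediate (not isolated)
8 | ethyl (2Z)-2-iodo-5-[(2R,3S)-2-methyl-3-{[(triethylsilyl)oxy]methyl}oxiran-2-yl]pent-2-enoate | CC[Si](CC)(CC)OC[C@@H]1O[C@]1(C)CC/C=C(\I)C(=O)OCC | intermediate
9 | (2Z)-2-iodo-5-[(2R,3S)-2-methyl-3-{[(triethylsilyl)oxy]methyl}oxiran-2-yl]pent-2-en-1-ol | CC[Si](CC)(CC)OC[C@@H]1O[C@]1(C)CC/C=C(\I)CO | intermediate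
10 | tert-butyl({(2Z)-2-iodo-5-[(2R,3S)-2-methyl-3-{[(triethylsilyl)oxy]methyl}oxiran-2-yl]pent-2-en-1-yl}oxy)dimethylsilane | CC[Si](CC)(CC)OC[C@@H]1O[C@]1(C)CC/C=C(\I)CO[Si](C)(C)C(C)(C)C | intermediate
11 | ethyl glyoxylate | CCOC(=O)C=O | starting material
12 | cis-2-butene | C/C=C\C | starting material
13 | (Z)-but-2-en-1-ylpotassium | [K+].[CH2-]/C=C\C | intermediate (not isolated)
14 | (Z)-but-2-en-1-yl-bis(isopinocampheyl)borane, Ipc from (+)-α-pinene | C/C=C\CB([C@@H]1C[C@@H]2C[C@@H](C2(C)C)[C@H]1C)[C@@H]1C[C@@H]2C[C@@H](C2(C)C)[C@H]1C | intermediate (not isolated)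
15 | bis(isopinocampheyl)borinic ester of 16 | C=C[C@@H](C)[C@H](OB([C@@H]1C[C@@H]2C[C@@H](C2(C)C)[C@H]1C)[C@@H]1C[C@@H]2C[C@@H](C2(C)C)[C@H]1C)C(=O)OCC | intermediate (not isolated)
16 | ethyl (2S,3R)-2-hydroxy-3-methylpent-4-enoate | C=C[C@@H](C)[C@H](O)C(=O)OCC | intermediate
17 | ethyl (2S,3R)-2-{[tert-butyl(dimethyl)silyl]oxy}-3-methylpent-4-enoate | C=C[C@@H](C)[C@H](O[Si](C)(C)C(C)(C)C)C(=O)OCC | intermediate
18 | diethyl (2-methylpropyl)phosphonate | CCOP(=O)(CC(C)C)OCC | starting material
19 | diethyl (1-lithio-2-methylpropyl)phosphonate | [Li]C(C(C)C)P(=O)(OCC)OCC | intermediate (not isolated)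
20 | diethyl [(5S,6R)-5-{[tert-butyl(dimethyl)silyl]oxy}-2,6-dimethyl-4-oxooct-7-en-3-yl]phosphonate (C3 epimers) | C=C[C@@H](C)[C@H](O[Si](C)(C)C(C)(C)C)C(=O)C(C(C)C)P(=O)(OCC)OCC | intermediate
21 | carbon monoxide | [C-]#[O+] | starting material
22 | diethyl [(5S,6R)-8-(9-borabicyclo[3.3.1]nonan-9-yl)-5-{[tert-butyl(dimethyl)silyl]oxy}-2,6-dimethyl-4-oxooctan-3-yl]phosphonate | B1(C2CCCC1CCC2)CC[C@@H](C)[C@H](O[Si](C)(C)C(C)(C)C)C(=O)C(C(C)C)P(=O)(OCC)OCC | intermediate (not isolated)
23 | diethyl [(5S,6R,10Z)-5-{[tert-butyl(dimethyl)silyl]oxy}-10-({[tert-butyl(dimethyl)silyl]oxy}methyl)-2,6-dimethyl-13-[(2R,3S)-2-methyl-3-{[(triethylsilyl)oxy]methyl}oxiran-2-yl]-4,9-dioxotridec-10-en-3-yl]phosphonate | CC[Si](CC)(CC)OC[C@@H]1O[C@]1(C)CC/C=C(/CO[Si](C)(C)C(C)(C)C)C(=O)CC[C@@H](C)[C@H](O[Si](C)(C)C(C)(C)C)C(=O)C(C(C)C)P(=O)(OCC)OCC | intermediate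
24 | diethyl [(5S,6R,10Z)-5-{[tert-butyl(dimethyl)silyl]oxy}-10-({[tert-butyl(dimethyl)silyl]oxy}methyl)-13-[(2R,3R)-3-formyl-2-methyloxiran-2-yl]-2,6-dimethyl-4,9-dioxotridec-10-en-3-yl]phosphonate (same spatial arrangement as 23; the descriptor at the oxirane CH changes by CIP only) | O=C[C@@H]1O[C@]1(C)CC/C=C(/CO[Si](C)(C)C(C)(C)C)C(=O)CC[C@@H](C)[C@H](O[Si](C)(C)C(C)(C)C)C(=O)C(C(C)C)P(=O)(OCC)OCC | intermediate
25 | (1E,3S,4R,7Z,12R,13S)-13,19-bis{[tert-butyl(dimethyl)silyl]oxy}-3,4-epoxycembra-1,7-diene-9,14-dione | CC(C)/C1=C\[C@@H]2O[C@]2(C)CC/C=C(/CO[Si](C)(C)C(C)(C)C)C(=O)CC[C@@H](C)[C@H](O[Si](C)(C)C(C)(C)C)C1=O | intermediate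
26 | (1E,3S,4R,7Z,12R,13S)-3,4-epoxy-13,19-dihydroxycembra-1,7-diene-9,14-dione (CNP0251075.1) | CC(C)/C1=C\[C@@H]2O[C@]2(C)CC/C=C(/CO)C(=O)CC[C@@H](C)[C@H](O)C1=O | target

## Step count and risks

Total step count: 13. Longest linear sequence: 10 steps (steps 1–6, then 10–13, from nerol); the ketophosphonate branch is 3 steps (7–9).

The three steps most likely to fail:

Step 10. The three-component carbonylative coupling may give CO-free direct coupling, or stall at the hindered 2-iodoalkene with the acidic ketophosphonate present. The fallback separates carbonylation from C–C coupling; it sets out from 10 and 22 and comes back at 23. Vinyl iodide 10 is thiocarbonylated (Pd(OAc)2, Xantphos, CO 1 atm, EtSH, Et3N, toluene, 60 °C) to the S-ethyl (Z)-thioester F1. F1 is then joined to alkylborane 22 by a Liebeskind–Srogl ketone synthesis (Pd2(dba)3, tri-2-furylphosphine, CuTC, Cs2CO3, THF) to give 23.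

Step 11. The activated DMSO may attack the β-ketophosphonate, or chloride may open the epoxide. The fallback uses two discrete operations; it sets out from 23 and comes back at 24. The primary TES ether is solvolysed selectively (PPTS, MeOH/CH2Cl2, 0 °C) to the epoxy alcohol F2, which is oxidised with Dess–Martin periodinane (NaHCO3, CH2Cl2, 0 °C) to 24.

Step 12. The hindered α-isopropyl phosphonate may not cyclise, or may oligomerise. The fallback reverses the order of the two couplings: the C1–C2 bond is made intermolecularly and the ring is closed by the palladium step while C2 is still a carbinol, so Pd(0) never meets a vinyl epoxide. It sets out from 17 and 10 and comes back at 25.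
- Ester 17 is converted (MeNHOMe·HCl, i-PrMgCl, THF, −20 °C) into the Weinreb amide F3, and this (i-BuMgCl, THF, 0 °C) into the isobutyl ketone F4.
- Vinyl iodide 10 is oxidised under the conditions of step 11 to the iodo epoxy-aldehyde F5.
- The kinetic lithium enolate of F4 (LDA, THF, −78 °C; deprotonation on the CH2 side, away from the OTBS-bearing carbon) adds to F5 to give the aldol F6 (C1/C2 epimers, both centres later sp2).
- Hydroboration with excess 9-BBN gives the alkylborane F7.
- Intramolecular carbonylative B-alkyl Suzuki coupling (Pd(PPh3)4, K3PO4, CO, high dilution) gives the macrocyclic β-hydroxy ketone F8.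
- Mesylation and E1cB elimination (MsCl, Et3N, then DBU) give 25.

Further compounds

F1 | step 10 | S-ethyl (2Z)-2-({[tert-butyl(dimethyl)silyl]oxy}methyl)-5-[(2R,3S)-2-methyl-3-{[(triethylsilyl)oxy]methyl}oxiran-2-yl]pent-2-enethioate | CC[Si](CC)(CC)OC[C@@H]1O[C@]1(C)CC/C=C(/CO[Si](C)(C)C(C)(C)C)C(=O)SCC
F2 | step 11 | diethyl [(5S,6R,10Z)-5-{[tert-butyl(dimethyl)silyl]oxy}-10-({[tert-butyl(dimethyl)silyl]oxy}methyl)-13-[(2R,3S)-3-(hydroxymethyl)-2-methyloxiran-2-yl]-2,6-dimethyl-4,9-dioxotridec-10-en-3-yl]phosphonate | OC[C@@H]1O[C@]1(C)CC/C=C(/CO[Si](C)(C)C(C)(C)C)C(=O)CC[C@@H](C)[C@H](O[Si](C)(C)C(C)(C)C)C(=O)C(C(C)C)P(=O)(OCC)OCC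
F3 | step 12 | (2S,3R)-2-{[tert-butyl(dimethyl)silyl]oxy}-N-methoxy-N,3-dimethylpent-4-enamide | C=C[C@@H](C)[C@H](O[Si](C)(C)C(C)(C)C)C(=O)N(C)OC
F4 | step 12 | (5S,6R)-5-{[tert-butyl(dimethyl)silyl]oxy}-2,6-dimethyloct-7-en-4-one | C=C[C@@H](C)[C@H](O[Si](C)(C)C(C)(C)C)C(=O)CC(C)C
F5 | step 12 | (2R,3R)-3-[(3Z)-5-{[tert-butyl(dimethyl)silyl]oxy}-4-iodopent-3-en-1-yl]-3-methyloxirane-2-carbaldehyde | O=C[C@@H]1O[C@]1(C)CC/C=C(\I)CO[Si](C)(C)C(C)(C)C
F6 | step 12 | aldol of F4 (C1) with F5 (C2): open-chain 2-hydroxy-14-ketone with C8 iodide and C10=C11 vinyl (C1/C2 epimers) | C=C[C@@H](C)[C@H](O[Si](C)(C)C(C)(C)C)C(=O)C(C(C)C)C(O)[C@@H]1O[C@]1(C)CC/C=C(\I)CO[Si](C)(C)C(C)(C)C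
F7 | step 12 | B-alkyl-9-BBN derivative of F6 (boron on C10) | B1(C2CCCC1CCC2)CC[C@@H](C)[C@H](O[Si](C)(C)C(C)(C)C)C(=O)C(C(C)C)C(O)[C@@H]1O[C@]1(C)CC/C=C(\I)CO[Si](C)(C)C(C)(C)C
F8 | step 12 | macrocyclic 2-hydroxy-1,2-dihydro derivative of 25 (C1/C2 epimers) | CC(C)C1C(O)[C@@H]2O[C@]2(C)CC/C=C(/CO[Si](C)(C)C(C)(C)C)C(=O)CC[C@@H](C)[C@H](O[Si](C)(C)C(C)(C)C)C1=O
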